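**Plan**

- Core numbering (cyclopenta[c]pyran): C1 (aryl), O2, C3 (acyl), C4 (methyl), C4a, C5, C6, C7 (methyl), C7a. Retrosynthetic cuts, in order: the O–CH3 bond of the chromone; the aryl–C1 and O2–C1 bonds, with the pyran contracted to a siloxycyclobutane by re-forming a C1–C4 bond; the C3–C(=O) bond of the 1,2-dione; the C1–C4 and C7a–C4a bonds; the C4=C4a double bond.
- Forward: cross-metathesis completes the chain of (S)-citronellal; one Michael–aldol event forms the cyclopentane and the cyclobutane together; the dione is installed by dithiane umpolung; the cyclobutane is then expanded to the dihydropyran while 4-hydroxy-5-methylcoumarin is attached at C1; O-methylation ends the route.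
- Enabling feature: C1 is an acetal-level carbon (O2 and the enolic arene both stabilise a cation there) and C4 is the α-carbon of the 1,2-dione whose enol oxygen is O2. The O2–C1 bond and a C1–C4 bond are therefore the two ways of closing one 1,4-zwitterion, and the C-closed form is a strained donor–acceptor cyclobutane (C1, C7a, C4a, C4) fused to the cyclopentane.
- Stereochemistry: C7 is bought with (S)-citronellal; C7a and C4a follow from it in the Michael–aldol step (allylic strain; cis fusion forced by the four-membered ring); C1 is set in the key step by attack on the convex face of the cis-fused oxocarbenium ion.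

Key step: step 10

Remark: (S)-citronellal and 1-(2-hydroxy-6-methylphenyl)ethanone are taken as catalogue compounds; the siloxycyclobutane intermediates are carried as mixtures of epimers at the siloxy-bearing and the methyl-bearing cyclobutane carbons, because both centres lose their configuration in the key step (their names use bicyclo[3.2.0]heptane locants).

**Route**

Step 1
Reactants: 1 (S)-citronellal [(3S)-3,7-dimethyloct-6-enal]; 2 methyl methacrylate
Product: 3 methyl (2E,6S)-2,6-dimethyl-8-oxooct-2-enoate
Conditions: second-generation Hoveyda–Grubbs catalyst (3 mol%), 2 (8 equiv), dimethyl carbonate, 80 °C, argon sweep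
Reagents that add atoms: none
Why: Olefin cross-metathesis of the trisubstituted alkene with the 1,1-disubstituted acrylate is driven by loss of volatile 2-methylpropene and should give the thermodynamically preferred E-enoate, while the aldehyde and the methyl-bearing stereocentre (β to the carbonyl, not enolisable) are untouched.

Step 2
Reactants: 3 methyl (2E,6S)-2,6-dimethyl-8-oxooct-2-enoate
Product: 5 methyl (1R,2S,5S)-7-[(tert-butyldimethylsilyl)oxy]-2,6-dimethylbicyclo[3.2.0]heptane-6-carboxylate (cis-fused; epimers at C6 and C7), via silyl enol ether 4 (not isolated)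
Conditions: TBSOTf (1.5 equiv), Et3N (2.5 equiv), CH2Cl2, −78 °C to rt
Reagents that add atoms: tert-butyldimethylsilyl trifluoromethanesulfonate, CC(C)(C)[Si](C)(C)OS(=O)(=O)C(F)(F)F
Why: Intramolecular Michael–aldol reaction (formal (2+2) cycloaddition of a silyl enol ether with an enoate): the enol ether carbon adds 5-exo to the silyl-triflate-activated enoate and the resulting ester silyl ketene acetal closes the four-membered ring on the silyloxocarbenium ion; the methyl-bearing centre controls both new ring-fusion centres through allylic 1,3-strain (its hydrogen lies in the enol ether plane and the tether delivers the acceptor from one face, so the methyl group ends trans to the siloxy-bearing carbon), and only the cis-disposed pair of chains can close to a cyclobutane.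

Step 3
Reactants: 5 methyl (1R,2S,5S)-7-[(tert-butyldimethylsilyl)oxy]-2,6-dimethylbicyclo[3.2.0]heptane-6-carboxylate
Product: 6 [(1R,2S,5S)-7-[(tert-butyldimethylsilyl)oxy]-2,6-dimethylbicyclo[3.2.0]heptan-6-yl]methanol
Conditions: iBu2AlH (3 equiv), CH2Cl2, −78 to 0 °C; aqueous potassium sodium tartrate
Reagents that add atoms: none
Why: Aluminium hydride reduction of a hindered ester to the neopentyl alcohol; the silyl ether and the cyclobutane are inert to the hydride at low temperature.

Step 4
Reactants: 6 [(1R,2S,5S)-7-[(tert-butyldimethylsilyl)oxy]-2,6-dimethylbicyclo[3.2.0]heptan-6-yl]methanol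
Product: 7 (1R,2S,5S)-7-[(tert-butyldimethylsilyl)oxy]-2,6-dimethylbicyclo[3.2.0]heptane-6-carbaldehyde
Conditions: Dess–Martin periodinane (1.5 equiv), pyridine, CH2Cl2, 0 °C to rt
Reagents that add atoms: none
Why: Dess–Martin oxidation of a primary alcohol to a non-enolisable aldehyde under buffered conditions that should leave the siloxycyclobutane closed.

Step 5
Reactants: 8 3-methylbutanal; 9 propane-1,3-dithiol
Product: 10 2-(2-methylpropyl)-1,3-dithiane
Conditions: BF3·OEt2 (10 mol%), CH2Cl2, 0 °C to rt
Reagents that add atoms: none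
Why: Lewis-acid-catalysed thioacetalisation of an aldehyde, giving the masked isovaleryl anion precursor.

Step 6
Reactants: 7 (1R,2S,5S)-7-[(tert-butyldimethylsilyl)oxy]-2,6-dimethylbicyclo[3.2.0]heptane-6-carbaldehyde; 10 2-(2-methylpropyl)-1,3-dithiane
Product: 12 [(1R,2S,5S)-7-[(tert-butyldimethylsilyl)oxy]-2,6-dimethylbicyclo[3.2.0]heptan-6-yl][2-(2-methylpropyl)-1,3-dithian-2-yl]methanol (carbinol epimers), via lithiated dithiane 11 (not isolated)
Conditions: 10 (1.5 equiv), nBuLi, THF, −30 °C; then 7, −78 °C; aq. NH4Cl at −78 °C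
Reagents that add atoms: none
Why: Corey–Seebach umpolung: the 2-lithio-1,3-dithiane adds as an isovaleryl anion equivalent to the non-enolisable aldehyde, and the cold quench is meant to prevent silyl migration to the new alkoxide; the carbinol configuration is irrelevant because it is oxidised next.

Step 7
Reactants: 12 [(1R,2S,5S)-7-[(tert-butyldimethylsilyl)oxy]-2,6-dimethylbicyclo[3.2.0]heptan-6-yl][2-(2-methylpropyl)-1,3-dithian-2-yl]methanol
Product: 13 [(1R,2S,5S)-7-[(tert-butyldimethylsilyl)oxy]-2,6-dimethylbicyclo[3.2.0]heptan-6-yl][2-(2-methylpropyl)-1,3-dithian-2-yl]methanone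
Conditions: Dess–Martin periodinane (1.5 equiv), pyridine, dry CH2Cl2, rt
Reagents that add atoms: none
Why: Dess–Martin oxidation of a secondary alcohol to the ketone; under anhydrous buffered conditions the dithiane should survive.

Step 8
Reactants: 13 [(1R,2S,5S)-7-[(tert-butyldimethylsilyl)oxy]-2,6-dimethylbicyclo[3.2.0]heptan-6-yl][2-(2-methylpropyl)-1,3-dithian-2-yl]methanone
Product: 14 1-[(1R,2S,5S)-7-[(tert-butyldimethylsilyl)oxy]-2,6-dimethylbicyclo[3.2.0]heptan-6-yl]-4-methylpentane-1,2-dione
Conditions: PhI(OCOCF3)2 (1.5 equiv), NaHCO3, MeCN/H2O 9:1, 0 °C, light excluded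
Reagents that add atoms: water, O
Why: Oxidative dethioketalisation with a hypervalent iodine reagent in buffered aqueous acetonitrile unmasks the 1,2-dione without acid strong enough to open the donor–acceptor cyclobutane.

Step 9
Reactants: 15 1-(2-hydroxy-6-methylphenyl)ethan-1-one; 16 diethyl carbonate
Product: 17 4-hydroxy-5-methyl-2H-chromen-2-one
Conditions: NaH (4 equiv), toluene, 110 °C; then aq. HCl
Reagents that add atoms: none
Why: Classical 4-hydroxycoumarin synthesis: Claisen-type C-ethoxycarbonylation of the methyl ketone enolate followed by lactonisation on the phenoxide.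

Step 10
Reactants: 14 1-[(1R,2S,5S)-7-[(tert-butyldimethylsilyl)oxy]-2,6-dimethylbicyclo[3.2.0]heptan-6-yl]-4-methylpentane-1,2-dione; 17 4-hydroxy-5-methyl-2H-chromen-2-one
Product: 19 4-hydroxy-5-methyl-3-[(1R,4aS,7S,7aR)-4,7-dimethyl-3-(3-methylbutanoyl)-1,4a,5,6,7,7a-hexahydrocyclopenta[c]pyran-1-yl]-2H-chromen-2-one, via silyl acetal 18 (not isolated)
Conditions: Sc(OTf)3 (10 mol%), 17 (1.2 equiv), MeCN, 4 Å molecular sieves, 0 °C to rt
Reagents that add atoms: none
Why: Sc(OTf)3 binds the 1,2-dione while the siloxy oxygen pushes, so the strained C1–C4 bond of the cyclobutane breaks heterolytically to a silyloxocarbenium ion at C1 and a chelated dione enolate at C4 (retro-Mukaiyama-aldol, the silyl ether version of a de Mayo fragmentation), the enolate oxygen recloses on C1 to the silyl acetal 18, and after loss of the silanolate C3 of the enolic coumarin 17 adds to the cyclic oxocarbenium ion. The closest known reaction types are the zwitterionic ring expansion of 2-donor-substituted cyclobutyl ketones to 2-donor-3,4-dihydro-2H-pyrans and the acid-mediated C-alkylation of 4-hydroxycoumarins by lactol derivatives. The dihydropyran closes by 6-(enolendo)-exo-trig attack of the enolate oxygen on the C1=O+ carbon, so the four-membered carbocycle C1–C7a–C4a–C4 becomes the six-membered ring C1–O2–C3–C4–C4a–C7a by insertion of O2 and C3, and the cis ring fusion is inherited from the cyclobutane. The only new stereocentre, C1, is set by substrate control: the coumarin attacks the convex face of the cis-fused oxocarbenium ion, anti to the C7a–C7 bond, which places the aryl group cis to H-7a, and because the addition is reversible under the acid the same exo isomer should also be favoured at equilibrium. The step needs O- rather than C-reclosure, no enolisation of the transient C1 electrophile toward C7a and only one coumarin per molecule; release of the cyclobutane strain and conjugation in the acyl enol ether make the expansion effectively one-way, and intramolecular capture by the enolate oxygen is expected to outrun enolisation or a second intermolecular addition.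

Step 11
Reactants: 19 4-hydroxy-5-methyl-3-[(1R,4aS,7S,7aR)-4,7-dimethyl-3-(3-methylbutanoyl)-1,4a,5,6,7,7a-hexahydrocyclopenta[c]pyran-1-yl]-2H-chromen-2-one
Product: 20 2-methoxy-5-methyl-3-[(1R,4aS,7S,7aR)-4,7-dimethyl-3-(3-methylbutanoyl)-1,4a,5,6,7,7a-hexahydrocyclopenta[c]pyran-1-yl]-4H-chromen-4-one (target)
Conditions: MeOTf (1.1 equiv), CH2Cl2, 0 °C to rt, no base; then aq. NaHCO3
Reagents that add atoms: methyl trifluoromethanesulfonate, COS(=O)(=O)C(F)(F)F
Why: O-Methylation of a vinylogous acid: a hard methylating agent should attack the neutral 4-hydroxycoumarin at the lactone carbonyl oxygen, its most basic site, and loss of the 4-OH proton from the 2-methoxychromenylium ion gives the 2-methoxychromone, as known for 4-hydroxy-2-pyranones.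

**Compound list**

1 | (S)-citronellal, (3S)-3,7-dimethyloct-6-enal | CC(C)=CCC[C@H](C)CC=O | starting material
2 | methyl methacrylate | C=C(C)C(=O)OC | starting material
3 | methyl (2E,6S)-2,6-dimethyl-8-oxooct-2-enoate | COC(=O)/C(C)=C/CC[C@H](C)CC=O | intermediate
4 | methyl (2E,6S,7Z)-8-[(tert-butyldimethylsilyl)oxy]-2,6-dimethylocta-2,7-dienoate (Z expected as main enol ether isomer) | COC(=O)/C(C)=C/CC[C@H](C)/C=C\O[Si](C)(C)C(C)(C)C | intermediate
5 | methyl (1R,2S,5S)-7-[(tert-butyldimethylsilyl)oxy]-2,6-dimethylbicyclo[3.2.0]heptane-6-carboxylate (epimers at C6 and C7) | CC(C)(C)[Si](C)(C)OC1C(C)(C(=O)OC)[C@H]2CC[C@H](C)[C@H]21 | intermediate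
6 | [(1R,2S,5S)-7-[(tert-butyldimethylsilyl)oxy]-2,6-dimethylbicyclo[3.2.0]heptan-6-yl]methanol (epimers at C6 and C7) | CC(C)(C)[Si](C)(C)OC1C(C)(CO)[C@H]2CC[C@H](C)[C@H]21 | intermediate
7 | (1R,2S,5S)-7-[(tert-butyldimethylsilyl)oxy]-2,6-dimethylbicyclo[3.2.0]heptane-6-carbaldehyde (epimers at C6 and C7) | CC(C)(C)[Si](C)(C)OC1C(C)(C=O)[C@H]2CC[C@H](C)[C@H]21 | intermediate
8 | 3-methylbutanal | CC(C)CC=O | starting material
9 | propane-1,3-dithiol | SCCCS | starting material
10 | 2-(2-methylpropyl)-1,3-dithiane | CC(C)CC1SCCCS1 | intermediate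
11 | 2-lithio-2-(2-methylpropyl)-1,3-dithiane | [Li]C1(CC(C)C)SCCCS1 | intermediate
12 | [(1R,2S,5S)-7-[(tert-butyldimethylsilyl)oxy]-2,6-dimethylbicyclo[3.2.0]heptan-6-yl][2-(2-methylpropyl)-1,3-dithian-2-yl]methanol (epimers at C6, C7 and the carbinol carbon) | CC(C)(C)[Si](C)(C)OC1C(C)(C(O)C3(CC(C)C)SCCCS3)[C@H]2CC[C@H](C)[C@H]21 | intermediate
13 | [(1R,2S,5S)-7-[(tert-butyldimethylsilyl)oxy]-2,6-dimethylbicyclo[3.2.0]heptan-6-yl][2-(2-methylpropyl)-1,3-dithian-2-yl]methanone (epimers at C6 and C7) | CC(C)(C)[Si](C)(C)OC1C(C)(C(=O)C3(CC(C)C)SCCCS3)[C@H]2CC[C@H](C)[C@H]21 | intermediate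
14 | 1-[(1R,2S,5S)-7-[(tert-butyldimethylsilyl)oxy]-2,6-dimethylbicyclo[3.2.0]heptan-6-yl]-4-methylpentane-1,2-dione (epimers at C6 and C7) | CC(C)(C)[Si](C)(C)OC1C(C)(C(=O)C(=O)CC(C)C)[C@H]2CC[C@H](C)[C@H]21 | intermediate
15 | 1-(2-hydroxy-6-methylphenyl)ethan-1-one | CC(=O)c1c(C)cccc1O | starting material
16 | diethyl carbonate | CCOC(=O)OCC | starting material
17 | 4-hydroxy-5-methyl-2H-chromen-2-one | Cc1cccc2oc(=O)cc(O)c12 | intermediate
18 | 1-[(4aS,7S,7aR)-1-[(tert-butyldimethylsilyl)oxy]-4,7-dimethyl-1,4a,5,6,7,7a-hexahydrocyclopenta[c]pyran-3-yl]-3-methylbutan-1-one (C1 epimers) | CC(C)(C)[Si](C)(C)OC1OC(C(=O)CC(C)C)=C(C)[C@H]2CC[C@H](C)[C@H]21 | intermediate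
19 | 4-hydroxy-5-methyl-3-[(1R,4aS,7S,7aR)-4,7-dimethyl-3-(3-methylbutanoyl)-1,4a,5,6,7,7a-hexahydrocyclopenta[c]pyran-1-yl]-2H-chromen-2-one | Cc1cccc2oc(=O)c(c(O)c12)[C@@H]1OC(C(=O)CC(C)C)=C(C)[C@H]2CC[C@H](C)[C@H]21 | intermediate
20 | 2-methoxy-5-methyl-3-[(1R,4aS,7S,7aR)-4,7-dimethyl-3-(3-methylbutanoyl)-1,4a,5,6,7,7a-hexahydrocyclopenta[c]pyran-1-yl]-4H-chromen-4-one | COc1oc2cccc(C)c2c(=O)c1[C@@H]1OC(C(=O)CC(C)C)=C(C)[C@H]2CC[C@H](C)[C@H]21 | target

**Step count and risks**

Total step count: 11. Longest linear sequence: 9 (steps 1, 2, 3, 4, 6, 7, 8, 10, 11).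

Steps most likely to fail:

Step 2. The 5-exo Michael addition may stop at the monocyclic stage, because closure of the four-membered ring onto a carbon that becomes quaternary is slow, and intermolecular aldol condensation of the aldehyde may compete. The fallback sets out from 3: the silyl enol ether 4 is prepared and isolated (TBSOTf, Et3N, CH2Cl2, −78 °C, short reaction time, non-aqueous work-up) and then closed by a triplet-sensitised intramolecular (2+2) photocycloaddition (300 nm, acetone as solvent and sensitiser). The 1,4-diradical formed by 5-exo bonding should collapse to the same cis-fused bicyclo[3.2.0]heptane, so the fallback returns to the route at 5; it makes no new compound (entry F0).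

Step 10. The ring-opened C1 electrophile may enolise toward C7a before it is captured, with loss of the ring-fusion configuration. A second coumarin may add to C1 before the enolate oxygen closes, and the facial selectivity of the arylation may be poor under kinetic control. The fallback sets out from 14 and separates the two events. Buffered fluoride (TBAF, AcOH, THF, 0 °C) frees the cyclobutanol, which undergoes retro-aldol opening and closes to 1-[(4aS,7S,7aR)-1-hydroxy-4,7-dimethyl-1,4a,5,6,7,7a-hexahydrocyclopenta[c]pyran-3-yl]-3-methylbutan-1-one F1. Acetylation (Ac2O, pyridine, DMAP) gives the anomeric acetate F2, which is coupled with 17 under BF3·OEt2 in MeCN at −20 °C. The fallback returns to the route at 19.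

Step 11. Methylation may take place at the 4-oxygen and give the isomeric 4-methoxycoumarin, and the acid released may reopen the ring at the aryl-bearing C1. The fallback sets out from 15 and installs the methoxy group before the coupling. CS2 and KOtBu in THF convert 15 into 4-hydroxy-5-methyl-2H-chromene-2-thione F3; S-methylation (MeI, K2CO3, acetone) gives 5-methyl-2-(methylsulfanyl)-4H-chromen-4-one F4; oxidation (mCPBA, CH2Cl2) gives 2-(methanesulfonyl)-5-methyl-4H-chromen-4-one F5; NaOMe in MeOH displaces the sulfinate to give 2-methoxy-5-methyl-4H-chromen-4-one F6. F6 is then used in place of 17 in the ring expansion and arylation of 14 (Sc(OTf)3, MeCN), which returns to the route directly at 20. This coupling is less certain than the one with 17, because C3 of a 2-methoxychromone is a weaker carbon nucleophile than the coumarin enol.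

Further compounds
F0 | step 2 | none | none
F1 | step 10 | 1-[(4aS,7S,7aR)-1-hydroxy-4,7-dimethyl-1,4a,5,6,7,7a-hexahydrocyclopenta[c]pyran-3-yl]-3-methylbutan-1-one | OC1OC(C(=O)CC(C)C)=C(C)[C@H]2CC[C@H](C)[C@H]21
F2 | step 10 | (4aS,7S,7aR)-4,7-dimethyl-3-(3-methylbutanoyl)-1,4a,5,6,7,7a-hexahydrocyclopenta[c]pyran-1-yl acetate | CC(=O)OC1OC(C(=O)CC(C)C)=C(C)[C@H]2CC[C@H](C)[C@H]21
F3 | step 11 | 4-hydroxy-5-methyl-2H-chromene-2-thione | Cc1cccc2oc(=S)cc(O)c12
F4 | step 11 | 5-methyl-2-(methylsulfanyl)-4H-chromen-4-one | CSc1cc(=O)c2c(C)cccc2o1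
F5 | step 11 | 2-(methanesulfonyl)-5-methyl-4H-chromen-4-one | CS(=O)(=O)c1cc(=O)c2c(C)cccc2o1
F6 | step 11 | 2-methoxy-5-methyl-4H-chromen-4-one | COc1cc(=O)c2c(C)cccc2o1
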